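**Retrosynthetic overview**
1. Target diacid ⇐ its di-tert-butyl ester; the C9 isopropenyl group is cut back to a secondary pinacol boronate (Zweifel olefination, retention at C9).
2. Key step: that boronate ⇐ a terminal alkene (fragment B) + an alkenyl iodide (fragment A) by one-flask enantioselective Pt-catalysed 1,2-diboration and Suzuki coupling of the primary C–B bond. This forms C7–C8, joins the halves and sets the only stereocentre by catalyst control.
3. Fragment A (both E alkenes): pent-4-yn-1-ol ⇒ Negishi carboalumination–iodination (6E), oxidation, Wittig with a homoprenyl-substituted stabilised ylide (2E).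
4. Fragment B (Z enoate): furylmethyl bromide + propargyl dianion/Boc2O ⇒ ynoate; syn hydrostannation–iodination, then Negishi coupling with butenylzinc, fixes 12Z.
5. Rings: none is formed; the furan is bought as furan-3-ylmethanol and carried through.

Assumption: the (S,S)-TADDOL-derived phosphonite is taken to give the (S)-1,2-bis(boronate) in step 9 (the sense that gives (R)-1,2-diols from 1-alkenes after oxidation); if the sense is the opposite, the (R,R)-ligand is used and nothing else changes.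

**Step 1**
Reactants: 1 tert-butyl (triphenyl-λ5-phosphanylidene)acetate; 2 5-bromo-2-methylpent-2-ene
Product: 4 tert-butyl 6-methyl-2-(triphenyl-λ5-phosphanylidene)hept-5-enoate, via phosphonium bromide 3 (not isolated)
Conditions: NaI (10 mol%), MeCN, reflux, 48 h; then 2 M aq. NaOH, CH2Cl2, rt
Reagents that add atoms: none
Why: C-alkylation of the stabilised ylide by the primary homoprenyl halide (iodide formed in situ by Finkelstein exchange) gives the phosphonium salt, which NaOH deprotonates to the α-branched stabilised Wittig ylide; no stereocentre is involved.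

**Step 2**
Reactants: 5 pent-4-yn-1-ol
Product: 7 (4E)-5-iodo-4-methylpent-4-en-1-ol, via alkenylalane 6 (not isolated)
Conditions: Me3Al (3 equiv), Cp2ZrCl2 (0.25 equiv), CH2Cl2, 0 °C → rt, 16 h; then I2 (1.2 equiv), THF, –30 → 0 °C; aq. work-up
Reagents that add atoms: trimethylaluminium C[Al](C)C; iodine II
Why: Negishi zirconium-catalysed carboalumination adds Me and Al syn across the terminal alkyne with Me on the internal carbon, and iodinolysis of the C–Al bond with retention fixes the (E)-trisubstituted alkenyl iodide.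

**Step 3**
Reactants: 7 (4E)-5-iodo-4-methylpent-4-en-1-ol
Product: 8 (4E)-5-iodo-4-methylpent-4-enal
Conditions: Dess–Martin periodinane (1.2 equiv), CH2Cl2, 0 °C → rt
Reagents that add atoms: none
Why: Dess–Martin oxidation takes the primary alcohol to the aldehyde under neutral conditions and leaves the alkenyl iodide untouched.

**Step 4**
Reactants: 8 (4E)-5-iodo-4-methylpent-4-enal; 4 tert-butyl 6-methyl-2-(triphenyl-λ5-phosphanylidene)hept-5-enoate
Product: 9 tert-butyl (2E,6E)-7-iodo-6-methyl-2-(4-methylpent-3-en-1-yl)hepta-2,6-dienoate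
Conditions: toluene, 90 °C, 12 h
Reagents that add atoms: none
Why: Wittig olefination with an α-branched stabilised ylide places the ester trans to the aldehyde-derived chain, giving the (2E)-enoate (expected ≥ 95:5).

**Step 5**
Reactants: 10 furan-3-ylmethanol
Product: 11 3-(bromomethyl)furan
Conditions: PBr3 (0.4 equiv), Et2O, 0 °C, 1 h; used at once
Reagents that add atoms: phosphorus tribromide BrP(Br)Br
Why: Bromination of the furylmethyl alcohol through its bromophosphite (SN2) is fast at 0 °C, and the labile bromide is not stored.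

**Step 6**
Reactants: 11 3-(bromomethyl)furan; 12 3-bromoprop-1-yne
Product: 15 tert-butyl 5-(furan-3-yl)pent-2-ynoate, via dilithiopropyne 13 (not isolated), via lithium acetylide 14 (not isolated)
Conditions: 12 (1.3 equiv), n-BuLi (2.6 equiv), TMEDA (1.3 equiv), Et2O/hexane, –78 °C; then 11, –78 → 0 °C; then Boc2O (1.5 equiv), –78 °C → rt
Reagents that add atoms: di-tert-butyl dicarbonate CC(C)(C)OC(=O)OC(=O)OC(C)(C)C
Why: Propargyl-dianion homologation: the more nucleophilic sp3 terminus of 1,3-dilithiopropyne displaces the furylmethyl bromide (SN2) and the surviving lithium acetylide is acylated by Boc2O to the tert-butyl ynoate in the same flask.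

**Step 7**
Reactants: 15 tert-butyl 5-(furan-3-yl)pent-2-ynoate
Product: 17 tert-butyl (2E)-5-(furan-3-yl)-2-iodopent-2-enoate, via alkenylstannane 16 (not isolated)
Conditions: Bu3SnH (1.05 equiv), Pd(PPh3)4 (2 mol%), THF, 0 °C → rt; then I2 (1.15 equiv), CH2Cl2, 0 °C
Reagents that add atoms: iodine II
Why: Palladium-catalysed hydrostannation of a 2-ynoate is a syn addition that puts tin α to the ester, so iododestannylation with retention gives the α-iodo enoate with the furylethyl chain cis to the ester.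

**Step 8**
Reactants: 17 tert-butyl (2E)-5-(furan-3-yl)-2-iodopent-2-enoate; 18 but-3-en-1-ylzinc bromide (commercial 0.5 M solution in THF, 1.5 equiv)
Product: 19 tert-butyl (2Z)-2-(but-3-en-1-yl)-5-(furan-3-yl)pent-2-enoate
Conditions: PdCl2(dppf) (3 mol%), THF, rt → 40 °C
Reagents that add atoms: none
Why: Negishi sp3–sp2 cross-coupling of a primary alkylzinc with the alkenyl iodide retains the alkene geometry, giving the (Z)-2-alkyl enoate and the terminal alkene needed for the key step.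

**Step 9**
Reactants: 19 tert-butyl (2Z)-2-(but-3-en-1-yl)-5-(furan-3-yl)pent-2-enoate; 9 tert-butyl (2E,6E)-7-iodo-6-methyl-2-(4-methylpent-3-en-1-yl)hepta-2,6-dienoate
Product: 21 di-tert-butyl (2E,6E,9R,12Z)-12-[3-(furan-3-yl)propylidene]-6-methyl-2-(4-methylpent-3-en-1-yl)-9-(4,4,5,5-tetramethyl-1,3,2-dioxaborolan-2-yl)trideca-2,6-dienedioate, via bis(boronate) 20 (not isolated)
Conditions: B2pin2 (1.05 equiv), Pt(dba)3 (3 mol%), (S,S)-3,5-diisopropylphenyl-TADDOL phenylphosphonite (6 mol%), THF, 60 °C, 3 h; then 9 (1.0 equiv), Pd(OAc)2 (2 mol%), RuPhos (2 mol%), KOH (3 equiv), THF/H2O 10:1, 70 °C, 12 h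
Reagents that add atoms: bis(pinacolato)diboron CC1(C)OB(OC1(C)C)B1OC(C)(C)C(C)(C)O1
Why: Tandem platinum-catalysed enantioselective alkene 1,2-diboration and chemoselective Suzuki–Miyaura coupling of the primary C–B bond: the chiral phosphonite–Pt catalyst selects one face of the only monosubstituted alkene and sets C9 as the (S)-bis(boronate), which is (9R) by CIP once the CH2B arm has been exchanged for the alkenyl group without touching the stereocentre; tert-butyl esters withstand the aqueous KOH.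

**Step 10**
Reactants: 21 the (9R)-boronate from step 9; 22 2-bromopropene
Product: 26 di-tert-butyl (2E,6E,9R,12Z)-12-[3-(furan-3-yl)propylidene]-6-methyl-2-(4-methylpent-3-en-1-yl)-9-(prop-1-en-2-yl)trideca-2,6-dienedioate, via isopropenyllithium 23 (not isolated), via borate complex 24 (not isolated), via iodo boronate 25 (not isolated)
Conditions: 22 (1.3 equiv), t-BuLi (2.6 equiv), Et2O, –78 °C; add to 21, THF, –78 °C, 30 min; I2 (1.3 equiv), THF, –78 °C; NaOMe (3 equiv), MeOH, –78 °C → rt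
Reagents that add atoms: none
Why: Zweifel olefination: isopropenyllithium adds to boron, iodine triggers a stereoretentive 1,2-shift of the secondary alkyl group from boron to carbon and methoxide-induced anti elimination of boron and iodide unveils the isopropenyl group, so C9 stays (R); the hindered tert-butyl enoates should survive a slight excess of alkenyllithium at –78 °C.

**Step 11**
Reactants: 26 the di-tert-butyl ester from step 10
Product: 28 (2E,6E,9R,12Z)-12-[3-(furan-3-yl)propylidene]-6-methyl-2-(4-methylpent-3-en-1-yl)-9-(prop-1-en-2-yl)trideca-2,6-dienedioic acid (CNP0235727.2), via bis(silyl) ester 27 (not isolated)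
Conditions: Me3SiOTf (6 equiv), 2,6-lutidine (10 equiv), CH2Cl2, 0 °C → rt; then H2O, pH 4 citrate buffer
Reagents that add atoms: none
Why: Silyl-triflate cleavage of tert-butyl esters (O-silylation, loss of the tert-butyl cation as isobutene) is buffered by 2,6-lutidine so that no Brønsted acid reaches the furan, the skipped diene or the (Z)-enoate, and the bis(silyl) ester hydrolyses on work-up.

**Compound list**
1 | tert-butyl (triphenyl-λ5-phosphanylidene)acetate | CC(C)(C)OC(=O)C=P(c1ccccc1)(c1ccccc1)c1ccccc1 | starting material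
2 | 5-bromo-2-methylpent-2-ene | CC(C)=CCCBr | starting material
3 | (1-tert-butoxy-6-methyl-1-oxohept-5-en-2-yl)triphenylphosphonium bromide (racemic) | CC(C)=CCCC(C(=O)OC(C)(C)C)[P+](c1ccccc1)(c1ccccc1)c1ccccc1.[Br-] | intermediate
4 | tert-butyl 6-methyl-2-(triphenyl-λ5-phosphanylidene)hept-5-enoate | CC(C)=CCCC(C(=O)OC(C)(C)C)=P(c1ccccc1)(c1ccccc1)c1ccccc1 | intermediate
5 | pent-4-yn-1-ol | C#CCCCO | starting material
6 | [(1E)-5-(dimethylalumanyloxy)-2-methylpent-1-en-1-yl]dimethylalumane | C[Al](C)OCCC/C(C)=C/[Al](C)C | intermediate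
7 | (4E)-5-iodo-4-methylpent-4-en-1-ol | OCCC/C(C)=C/I | intermediate
8 | (4E)-5-iodo-4-methylpent-4-enal | O=CCC/C(C)=C/I | intermediate
9 | tert-butyl (2E,6E)-7-iodo-6-methyl-2-(4-methylpent-3-en-1-yl)hepta-2,6-dienoate (fragment A) | CC(C)=CCC/C(C(=O)OC(C)(C)C)=C\CC/C(C)=C/I | intermediate
10 | furan-3-ylmethanol | OCc1ccoc1 | starting material
11 | 3-(bromomethyl)furan | BrCc1ccoc1 | intermediate
12 | 3-bromoprop-1-yne (propargyl bromide) | C#CCBr | starting material
13 | 1,3-dilithiopropyne | [Li]CC#C[Li] | intermediate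
14 | [4-(furan-3-yl)but-1-yn-1-yl]lithium | [Li]C#CCCc1ccoc1 | intermediate
15 | tert-butyl 5-(furan-3-yl)pent-2-ynoate | CC(C)(C)OC(=O)C#CCCc1ccoc1 | intermediate
16 | tert-butyl (2E)-5-(furan-3-yl)-2-(tributylstannyl)pent-2-enoate | CCCC[Sn](CCCC)(CCCC)/C(=C/CCc1ccoc1)C(=O)OC(C)(C)C | intermediate
17 | tert-butyl (2E)-5-(furan-3-yl)-2-iodopent-2-enoate | I/C(=C/CCc1ccoc1)C(=O)OC(C)(C)C | intermediate
18 | but-3-en-1-ylzinc bromide | C=CCC[Zn]Br | starting material
19 | tert-butyl (2Z)-2-(but-3-en-1-yl)-5-(furan-3-yl)pent-2-enoate (fragment B) | C=CCC/C(=C/CCc1ccoc1)C(=O)OC(C)(C)C | intermediate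
20 | tert-butyl (2Z)-2-[(3S)-3,4-bis(4,4,5,5-tetramethyl-1,3,2-dioxaborolan-2-yl)butyl]-5-(furan-3-yl)pent-2-enoate | CC1(C)OB(C[C@@H](CC/C(=C/CCc2ccoc2)C(=O)OC(C)(C)C)B2OC(C)(C)C(C)(C)O2)OC1(C)C | intermediate
21 | di-tert-butyl (2E,6E,9R,12Z)-12-[3-(furan-3-yl)propylidene]-6-methyl-2-(4-methylpent-3-en-1-yl)-9-(4,4,5,5-tetramethyl-1,3,2-dioxaborolan-2-yl)trideca-2,6-dienedioate | CC(C)=CCC/C(C(=O)OC(C)(C)C)=C\CC/C(C)=C/C[C@@H](CC/C(=C/CCc1ccoc1)C(=O)OC(C)(C)C)B1OC(C)(C)C(C)(C)O1 | intermediate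
22 | 2-bromopropene | C=C(C)Br | starting material
23 | prop-1-en-2-yllithium (isopropenyllithium) | [Li]C(C)=C | intermediate
24 | lithium borate of 21 carrying an isopropenyl group on boron (C9 unchanged) | [Li+].CC(C)=CCC/C(C(=O)OC(C)(C)C)=C\CC/C(C)=C/C[C@@H](CC/C(=C/CCc1ccoc1)C(=O)OC(C)(C)C)[B-]1(C(C)=C)OC(C)(C)C(C)(C)O1 | intermediate
25 | iodo boronate: C9 of the chain now carries C(CH3)(CH2I)B(pin) (both epimers at that new carbon) | CC(C)=CCC/C(C(=O)OC(C)(C)C)=C\CC/C(C)=C/C[C@@H](CC/C(=C/CCc1ccoc1)C(=O)OC(C)(C)C)C(C)(CI)B1OC(C)(C)C(C)(C)O1 | intermediate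
26 | di-tert-butyl (2E,6E,9R,12Z)-12-[3-(furan-3-yl)propylidene]-6-methyl-2-(4-methylpent-3-en-1-yl)-9-(prop-1-en-2-yl)trideca-2,6-dienedioate | CC(C)=CCC/C(C(=O)OC(C)(C)C)=C\CC/C(C)=C/C[C@@H](CC/C(=C/CCc1ccoc1)C(=O)OC(C)(C)C)C(C)=C | intermediate
27 | bis(trimethylsilyl) (2E,6E,9R,12Z)-12-[3-(furan-3-yl)propylidene]-6-methyl-2-(4-methylpent-3-en-1-yl)-9-(prop-1-en-2-yl)trideca-2,6-dienedioate | CC(C)=CCC/C(C(=O)O[Si](C)(C)C)=C\CC/C(C)=C/C[C@@H](CC/C(=C/CCc1ccoc1)C(=O)O[Si](C)(C)C)C(C)=C | intermediate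
28 | (2E,6E,9R,12Z)-12-[3-(furan-3-yl)propylidene]-6-methyl-2-(4-methylpent-3-en-1-yl)-9-(prop-1-en-2-yl)trideca-2,6-dienedioic acid | C=C(C)[C@@H](C/C=C(\C)CC/C=C(\CCC=C(C)C)C(=O)O)CC/C(=C/CCc1ccoc1)C(=O)O | target

**Totals**
Total steps: 11. Longest linear sequence: 7 (steps 5, 6, 7, 8, 9, 10, 11, from furan-3-ylmethanol).

**Three steps most likely to fail, with fallbacks**

Step 9. The diboration has to stay enantioselective on a fully functionalised alkene, and the coupling runs in hot aqueous KOH. The fallback sets out from alkenyl iodide 9 and comes back at 26, bypassing steps 9 and 10. Isopropenyllithium 23 is added to commercial vinylboronic acid pinacol ester (THF, –78 °C) to give lithium (pinacolato)(prop-1-en-2-yl)(vinyl)borate F1. A palladium-catalysed enantioselective conjunctive cross-coupling of this borate with 9 (Pd(OAc)2, the MandyPhos enantiomer that gives 9R, NaOTf, THF, 60 °C) moves the isopropenyl group from boron to the vinyl carbon. It gives the allylic boronate tert-butyl (2E,6E,9R)-6,10-dimethyl-2-(4-methylpent-3-en-1-yl)-9-(4,4,5,5-tetramethyl-1,3,2-dioxaborolan-2-yl)undeca-2,6,10-trienoate F2, in which C9 already carries the isopropenyl group. Two Matteson homologations with LiCH2Cl (BrCH2Cl, n-BuLi, THF, –78 °C → rt) insert CH2 groups with retention. The first gives the 9-[(4,4,5,5-tetramethyl-1,3,2-dioxaborolan-2-yl)methyl] analogue F3 and the second the 9-[2-(4,4,5,5-tetramethyl-1,3,2-dioxaborolan-2-yl)ethyl] analogue F4. B-alkyl Suzuki–Miyaura coupling of the latter with iodo enoate 17 (Pd(OAc)2, RuPhos, K3PO4, toluene/H2O, 80 °C) gives 26.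

Step 10. The alkenyllithium meets two tert-butyl enoates. The fallback sets out from 21 and comes back at 28: the esters are removed first and the Zweifel step is run on the dicarboxylate. Me3SiOTf/2,6-lutidine (CH2Cl2, 0 °C) converts 21 into the bis(trimethylsilyl) ester boronate F5, and aqueous work-up gives the diacid boronate (2E,6E,9R,12Z)-12-[3-(furan-3-yl)propylidene]-6-methyl-2-(4-methylpent-3-en-1-yl)-9-(4,4,5,5-tetramethyl-1,3,2-dioxaborolan-2-yl)trideca-2,6-dienedioic acid F6. Isopropenyllithium 23 (3.4 equiv, THF, –78 °C) first deprotonates both acids, giving carboxylates that are inert to organolithiums at this temperature, and then forms the trilithium borate dicarboxylate F7. I2 gives the dilithium iodo boronate dicarboxylate F8, and NaOMe/MeOH followed by acidification to pH 4 gives 28 directly. This answers the ester/organolithium clash but not an iodine side reaction on the polyene.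

Step 11. A Lewis acid is used next to a furan, a skipped diene and a (Z)-enoate. The fallback sets out from 26 and comes back at 28 by a redox detour instead of solvolysis. i-Bu2AlH (CH2Cl2, –78 → 0 °C) reduces both esters to the bis(allylic) diol (2E,6E,9R,12Z)-12-[3-(furan-3-yl)propylidene]-6-methyl-2-(4-methylpent-3-en-1-yl)-9-(prop-1-en-2-yl)trideca-2,6-diene-1,13-diol F9. MnO2 (CH2Cl2, rt) gives the corresponding trideca-2,6-dienedial F10. Buffered chlorite oxidation (NaClO2, NaH2PO4, 2-methylbut-2-ene in excess, t-BuOH/H2O, 0 °C) then gives 28. The dial is oxidised on without chromatography to limit Z to E isomerisation of the enal, and the chlorite step must be checked for furan oxidation.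

**Further compounds**
F1 | step 9 | lithium (pinacolato)(prop-1-en-2-yl)(vinyl)borate | [Li+].C=C[B-]1(C(C)=C)OC(C)(C)C(C)(C)O1
F2 | step 9 | tert-butyl (2E,6E,9R)-6,10-dimethyl-2-(4-methylpent-3-en-1-yl)-9-(4,4,5,5-tetramethyl-1,3,2-dioxaborolan-2-yl)undeca-2,6,10-trienoate | CC(C)=CCC/C(C(=O)OC(C)(C)C)=C\CC/C(C)=C/C[C@@H](B1OC(C)(C)C(C)(C)O1)C(C)=C
F3 | step 9 | tert-butyl (2E,6E,9R)-6,10-dimethyl-2-(4-methylpent-3-en-1-yl)-9-[(4,4,5,5-tetramethyl-1,3,2-dioxaborolan-2-yl)methyl]undeca-2,6,10-trienoate | CC(C)=CCC/C(C(=O)OC(C)(C)C)=C\CC/C(C)=C/C[C@@H](CB1OC(C)(C)C(C)(C)O1)C(C)=C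
F4 | step 9 | tert-butyl (2E,6E,9R)-6,10-dimethyl-2-(4-methylpent-3-en-1-yl)-9-[2-(4,4,5,5-tetramethyl-1,3,2-dioxaborolan-2-yl)ethyl]undeca-2,6,10-trienoate | CC(C)=CCC/C(C(=O)OC(C)(C)C)=C\CC/C(C)=C/C[C@@H](CCB1OC(C)(C)C(C)(C)O1)C(C)=C
F5 | step 10 | bis(trimethylsilyl) (2E,6E,9R,12Z)-12-[3-(furan-3-yl)propylidene]-6-methyl-2-(4-methylpent-3-en-1-yl)-9-(4,4,5,5-tetramethyl-1,3,2-dioxaborolan-2-yl)trideca-2,6-dienedioate | CC(C)=CCC/C(C(=O)O[Si](C)(C)C)=C\CC/C(C)=C/C[C@@H](CC/C(=C/CCc1ccoc1)C(=O)O[Si](C)(C)C)B1OC(C)(C)C(C)(C)O1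
F6 | step 10 | (2E,6E,9R,12Z)-12-[3-(furan-3-yl)propylidene]-6-methyl-2-(4-methylpent-3-en-1-yl)-9-(4,4,5,5-tetramethyl-1,3,2-dioxaborolan-2-yl)trideca-2,6-dienedioic acid | CC(C)=CCC/C(C(=O)O)=C\CC/C(C)=C/C[C@@H](CC/C(=C/CCc1ccoc1)C(=O)O)B1OC(C)(C)C(C)(C)O1
F7 | step 10 | trilithium borate dicarboxylate (isopropenyl on boron, both acids as carboxylates) | [Li+].[Li+].[Li+].CC(C)=CCC/C(C(=O)[O-])=C\CC/C(C)=C/C[C@@H](CC/C(=C/CCc1ccoc1)C(=O)[O-])[B-]1(C(C)=C)OC(C)(C)C(C)(C)O1
F8 | step 10 | dilithium iodo boronate dicarboxylate (C9 carries C(CH3)(CH2I)B(pin), both epimers at that carbon) | [Li+].[Li+].CC(C)=CCC/C(C(=O)[O-])=C\CC/C(C)=C/C[C@@H](CC/C(=C/CCc1ccoc1)C(=O)[O-])C(C)(CI)B1OC(C)(C)C(C)(C)O1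
F9 | step 11 | (2E,6E,9R,12Z)-12-[3-(furan-3-yl)propylidene]-6-methyl-2-(4-methylpent-3-en-1-yl)-9-(prop-1-en-2-yl)trideca-2,6-diene-1,13-diol | CC(C)=CCC/C(CO)=C\CC/C(C)=C/C[C@@H](CC/C(=C/CCc1ccoc1)CO)C(C)=C
F10 | step 11 | (2E,6E,9R,12Z)-12-[3-(furan-3-yl)propylidene]-6-methyl-2-(4-methylpent-3-en-1-yl)-9-(prop-1-en-2-yl)trideca-2,6-dienedial | CC(C)=CCC/C(C=O)=C\CC/C(C)=C/C[C@@H](CC/C(=C/CCc1ccoc1)C=O)C(C)=C
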